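**Retrosynthetic overview**
- The plan rests on the 1,4-relationship of the C2 ketone and the C9 oxygen through C1 and C10. With C9 as a ketone, C1 is the β-carbon of an exocyclic C10=C1 enone, so ring A (C1–C5, C10) is cut at C1–C2 into a C2 acyl radical (from a Se-phenyl selenoester) and an α-methylene ketone on ring B (C5–C10).
- Ring B is bought. Carvone supplies C5–C10, the C7 isopropenyl group and, as its ring methyl, C1. MeLi addition and oxidative 1,3-transposition of (R)-carvone add the C5 methyl and give (S)-3-methylcarvone.
- C8–O comes from α′-hydroxylation. C4–C5 comes from a conjugate (Z)-crotylation anti to the isopropenyl group, with silyl capture of the C9=C10 enolate. That capture allows regiospecific C10 selenenylation and selenoxide elimination to C10=C1, and the vinyl end becomes C2.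
- Ring order: ring B (chiral pool), then ring A (step 12). Afterwards: C2 ketal, β-face reduction of C9, tiglate at O9, release of O8 and C2, (R)-2-methylbutanoate at O8.

Key step: step 12

Assumption: eremophilane numbering is used from compound 3 on, β is the face of the C4 and C5 methyl groups (target: 4S,5R,7R,8R,9S,10S, acyl part 2R), and cis-2-butene, tigloyl chloride, N-(phenylseleno)phthalimide and (R)-2-methylbutanoic acid are taken as purchasable.

**Step 1**
Reactants: 1 (R)-(−)-carvone
Product: 2 (5R)-1,2-dimethyl-5-(prop-1-en-2-yl)cyclohex-2-en-1-ol (both carbinol epimers)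
Conditions: MeLi, Et2O, −78 → 0 °C
Reagents that add atoms: methyllithium, [Li]C
Why: 1,2-addition of a hard organolithium to the enone carbonyl brings in the future C5 methyl, and the carbinol configuration does not matter because that centre becomes sp2 in step 2.

**Step 2**
Reactants: 2 tertiary allylic alcohol
Product: 3 (S)-3-methylcarvone = (5S)-2,3-dimethyl-5-(prop-1-en-2-yl)cyclohex-2-en-1-one
Conditions: C5H5NH[CrO3Cl] (pyridinium chlorochromate), silica gel, CH2Cl2, rt
Reagents that add atoms: pyridinium chlorochromate, c1cc[nH+]cc1.[O-][Cr](=O)(=O)Cl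
Why: Babler–Dauben oxidative 1,3-transposition moves the tertiary allylic chromate ester to the other allylic terminus and oxidises it there, and because the stereocentre lies opposite the methyl-bearing ring carbon this exchange swaps its two CH2 neighbours, so (R)-carvone ends as the (S)-enone with the C7 configuration of the target.

**Step 3**
Reactants: 3 (S)-3-methylcarvone
Product: 5 (5R,6R)-6-hydroxy-2,3-dimethyl-5-(prop-1-en-2-yl)cyclohex-2-en-1-one (8α-OH trans to 7β-isopropenyl), via lithium dienolate 4 (not isolated)
Conditions: LiN(i-Pr)2, THF, −78 °C; then 2-(phenylsulfonyl)-3-phenyloxaziridine, −78 °C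
Reagents that add atoms: 2-(phenylsulfonyl)-3-phenyloxaziridine, O=S(=O)(c1ccccc1)N1OC1c1ccccc1
Why: Kinetic α′-deprotonation gives the cross-conjugated dienolate, and electrophilic enolate hydroxylation with an N-sulfonyloxaziridine delivers oxygen to C8 anti to the adjacent isopropenyl group, which is also the thermodynamic trans-diequatorial arrangement at this epimerisable centre.

**Step 4**
Reactants: 5 α′-hydroxy enone
Product: 6 8α-(tert-butyldimethylsilyloxy) enone (TBS ether of 5)
Conditions: TBSCl, imidazole, DMF, rt
Reagents that add atoms: tert-butyldimethylsilyl chloride, CC(C)(C)[Si](C)(C)Cl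
Why: Imidazole-promoted silylation of the only hydroxyl group blocks O8 until the end game and creates no stereocentre.

**Step 5**
Reactants: 7 cis-2-butene
Product: 9 (Z)-but-2-enyl(tributyl)stannane, via (Z)-crotylpotassium 8 (not isolated)
Conditions: n-BuLi, KOt-Bu, THF, −78 → −25 °C; then Bu3SnCl, −78 °C
Reagents that add atoms: tributyltin chloride, CCCC[Sn](Cl)(CCCC)CCCC
Why: Superbase allylic metalation of cis-2-butene gives the configurationally stable (Z)-crotylpotassium, which is stannylated at its unsubstituted terminus with retention of the Z geometry.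

**Step 6**
Reactants: 6 silyloxy enone; 9 (Z)-but-2-enyl(tributyl)stannane
Product: 10 ring B C9=C10 TBS enol ether carrying 5β-methyl 5α-[(2S)-but-3-en-2-yl] 7β-isopropenyl and 8α-OTBS
Conditions: TBSOTf, 2,6-di-tert-butyl-4-methylpyridine, CH2Cl2, −78 → −30 °C
Reagents that add atoms: (Z)-but-2-enyl(tributyl)stannane 9, C/C=C\C[Sn](CCCC)(CCCC)CCCC; tert-butyldimethylsilyl trifluoromethanesulfonate, CC(C)(C)[Si](C)(C)OS(=O)(=O)C(F)(F)F
Why: In this silyl-triflate-promoted conjugate allylation with an allylstannane (Hosomi–Sakurai type, SE2′ through the γ-carbon) O-silylation activates the tetrasubstituted enone, axial attack on the α face anti to the 7β-isopropenyl sets C5, an open transition state with C4–H turned over ring B and the Z-alkene synclinal over C10 (methyl and CH2Sn pointing outwards) should set C4, and the retained silyl group fixes the enol ether at C9=C10 so that no later base has to choose between C8–H and C10–H.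

**Step 7**
Reactants: 10 vinyl enol ether
Product: 12 primary alcohol (C2–OH) of the ring B enol ether, via alkyldisiamylborane 11 (not isolated)
Conditions: [(CH3)2CHCH(CH3)]2BH (from BH3·THF and 2-methylbut-2-ene), THF, 0 °C; then aq. NaOH, 30% H2O2, 0 °C
Reagents that add atoms: hydrogen peroxide, OO
Why: Anti-Markovnikov hydroboration–oxidation with a bulky dialkylborane takes the monosubstituted vinyl group well ahead of the 1,1-disubstituted isopropenyl and the tetrasubstituted enol ether, and it is placed before the enone exists because boranes would reduce an α-methylene ketone.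

**Step 8**
Reactants: 12 hydroxy enol ether
Product: 13 10β-phenylseleno C9 ketone
Conditions: PhSeCl, CH2Cl2, −78 → −20 °C
Reagents that add atoms: benzeneselenenyl chloride, Cl[Se]c1ccccc1
Why: Electrophilic selenenylation of a silyl enol ether is regiospecific for C10, is much faster than attack on the isopropenyl group, tolerates the free alcohol, and should bring selenium in from the β face opposite the axial C5 side chain (a centre that is erased in step 9).

**Step 9**
Reactants: 13 α-seleno ketone
Product: 15 ring B α-methylene ketone (C10=C1) bearing the C2 primary alcohol, via selenoxide 14 (not isolated)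
Conditions: m-CPBA (1 equiv), CH2Cl2, −78 °C; then warm to 0 °C
Reagents that add atoms: none
Why: Selenoxide syn-elimination can only take a hydrogen from the C1 methyl because C5 is quaternary, so the exocyclic enone is the sole regioisomer, and one equivalent of peracid at low temperature oxidises selenium far faster than either alkene.

**Step 10**
Reactants: 15 hydroxy α-methylene ketone
Product: 16 (3S)-3-(ring B)butanoic acid (C2 carboxylic acid)
Conditions: TEMPO (cat.), PhI(OAc)2, MeCN–H2O, rt
Reagents that add atoms: water, O
Why: Oxoammonium-mediated oxidation takes the primary alcohol through the aldehyde hydrate to the acid in a weakly acidic medium that leaves the enone, the isopropenyl group and the silyl ether untouched.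

**Step 11**
Reactants: 16 carboxylic acid
Product: 17 Se-phenyl selenoester of 16 (key precursor: C9 ketone C10=C1 methylene 8α-OTBS 7β-isopropenyl C2(=O)SePh)
Conditions: N-(phenylseleno)phthalimide and Bu3P premixed, THF, −30 °C; then 16, −30 → 0 °C
Reagents that add atoms: N-(phenylseleno)phthalimide, O=C1c2ccccc2C(=O)N1[Se]c1ccccc1
Why: In this phosphonium-type redox condensation of a carboxylic acid, premixing consumes the phosphine and the selenolate is released only next to the acyloxyphosphonium ion, so neither free Bu3P nor free PhSeH (which the diselenide/phosphine variant would liberate) is left to add to C1.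

**Step 12**
Reactants: 17 selenoester
Product: 18 cis-decalin-2,9-dione (10β-H) carrying 4β,5β-dimethyl 7β-isopropenyl and 8α-OTBS
Conditions: Bu3SnH and AIBN added over several hours, PhH (0.005 M), reflux
Reagents that add atoms: none
Why: The stannyl radical removes the PhSe group of 17, and the nucleophilic C2 acyl radical, which loses CO only slowly because that would leave a primary radical, adds to the unsubstituted electron-poor terminus C1 of the C10=C1–C9=O enone; the C9-stabilised C10 radical then takes hydrogen from Bu3SnH and carries the chain. This is the known acyl selenide/Bu3SnH acyl radical cyclisation onto enone and α-methylene carbonyl acceptors. Ring A (C1–C5, C10) closes 6-endo-trig, because the 5-exo mode would require attack on the fully substituted C10 next to quaternary C5 and would leave an unstabilised primary radical. The only new stereocentre, C10, is set by hydrogen delivery to the β face, since the new ring hangs from the axial α bond C5–C4 and covers the α face; the cis fusion is also the thermodynamic one (a trans fusion would force the 5β-methyl and the 7β-isopropenyl into a 1,3-diaxial contact), so any 10α-H epimer can be equilibrated through the C9 enol. The step needs attack at C1 rather than at the isopropenyl group, and ring closure ahead of reduction to the aldehyde; polarity matching and proximity secure the first, high dilution with slow stannane addition the second.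

**Step 13**
Reactants: 18 dione
Product: 19 C2 ethylene ketal of 18
Conditions: TMSOCH2CH2OTMS, TMSOTf (cat.), CH2Cl2, −78 → −20 °C
Reagents that add atoms: 1,2-bis(trimethylsilyloxy)ethane, C[Si](C)(C)OCCO[Si](C)(C)C
Why: Silyl-triflate-catalysed ketalisation picks C2, which is flanked by two CH2 groups, over C9, which is crowded by C8–OTBS and the ring-fusion carbon and whose oxocarbenium ion is destabilised by the α-oxygen, and the cold anhydrous medium spares the silyl ether and the isopropenyl group.

**Step 14**
Reactants: 19 keto ketal
Product: 20 9α-alcohol (axial and cis to 8α-OTBS)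
Conditions: LiBH(s-Bu)3, THF, −78 → −20 °C
Reagents that add atoms: none
Why: In this bulky borohydride reduction ring A and the syn-axial C5–C4 bond close the α face of ring B, so hydride arrives on the equatorial trajectory from the convex β face and sets C9 as the axial 9α-alcohol.

**Step 15**
Reactants: 20 9α-alcohol; 21 tigloyl chloride
Product: 22 9α-tiglate
Conditions: 21, DMAP, pyridine, 50 °C
Reagents that add atoms: tigloyl chloride 21, C/C=C(\C)C(=O)Cl
Why: DMAP-catalysed acylation through the acylpyridinium ion esterifies the only free hydroxyl group, pyridine instead of a trialkylamine avoids vinylketene formation and deconjugation, and the E geometry of the tiglate is the stable one.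

**Step 16**
Reactants: 22 silyl ether ketal
Product: 23 8α-hydroxy-9α-tigloyloxy 2-ketone
Conditions: 48% aq. HF, MeCN, 0 °C → rt
Reagents that add atoms: water, O
Why: Acidic fluoride cleaves the C8 silyl ether and the aqueous acid hydrolyses the unhindered dioxolane in one operation, and the acidic medium (unlike basic fluoride) should suppress migration of the tigloyl group from O9 to O8.

**Step 17**
Reactants: 23 hydroxy ketone; 24 (R)-2-methylbutanoic acid
Product: 25 CNP0312791.1 (target)
Conditions: 24, DCC, DMAP (cat.), CH2Cl2, 0 °C → rt
Reagents that add atoms: (R)-2-methylbutanoic acid 24, CC[C@@H](C)C(=O)O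
Why: Steglich esterification acylates the equatorial 8α-hydroxyl group, and carbodiimide activation avoids a ketene pathway, so the (R) centre bought with 24 is kept.

**Compound list**
1 | (R)-(−)-carvone | CC1=CC[C@H](CC1=O)C(C)=C | starting material
2 | (5R)-1,2-dimethyl-5-(prop-1-en-2-yl)cyclohex-2-en-1-ol, carbinol epimers | CC1=CC[C@H](CC1(C)O)C(C)=C | intermediate
3 | (S)-3-methylcarvone | C=C(C)[C@H]1CC(C)=C(C)C(=O)C1 | intermediate
4 | lithium cross-conjugated dienolate of 3 | C=C(C)[C@H]1CC(C)=C(C)C([O-])=C1.[Li+] | intermediate
5 | (5R,6R)-6-hydroxy-3-methylcarvone (8α-OH) | C=C(C)[C@H]1CC(C)=C(C)C(=O)[C@@H]1O | intermediate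
6 | TBS ether of 5 | C=C(C)[C@H]1CC(C)=C(C)C(=O)[C@@H]1O[Si](C)(C)C(C)(C)C | intermediate
7 | cis-2-butene | C/C=C\C | starting material
8 | (Z)-crotylpotassium | C/C=C\[CH2-].[K+] | intermediate
9 | (Z)-but-2-enyl(tributyl)stannane | C/C=C\C[Sn](CCCC)(CCCC)CCCC | intermediate
10 | C9=C10 TBS enol ether, 5α-[(2S)-but-3-en-2-yl], 5β-methyl, 7β-isopropenyl, 8α-OTBS | C=C(C)[C@H]1C[C@](C)([C@@H](C)C=C)C(C)=C(O[Si](C)(C)C(C)(C)C)[C@@H]1O[Si](C)(C)C(C)(C)C | intermediate
11 | C2 disiamylborane of 10 | C=C(C)[C@H]1C[C@](C)([C@@H](C)CCB(C(C)C(C)C)C(C)C(C)C)C(C)=C(O[Si](C)(C)C(C)(C)C)[C@@H]1O[Si](C)(C)C(C)(C)C | intermediate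
12 | C2 primary alcohol, enol ether intact | C=C(C)[C@H]1C[C@](C)([C@@H](C)CCO)C(C)=C(O[Si](C)(C)C(C)(C)C)[C@@H]1O[Si](C)(C)C(C)(C)C | intermediate
13 | 10β-phenylseleno C9 ketone | C=C(C)[C@H]1C[C@](C)([C@@H](C)CCO)[C@@](C)([Se]c2ccccc2)C(=O)[C@@H]1O[Si](C)(C)C(C)(C)C | intermediate
14 | selenoxide of 13 | C=C(C)[C@H]1C[C@](C)([C@@H](C)CCO)[C@@](C)([Se](=O)c2ccccc2)C(=O)[C@@H]1O[Si](C)(C)C(C)(C)C | intermediate
15 | α-methylene ketone with C2 alcohol | C=C(C)[C@H]1C[C@](C)([C@@H](C)CCO)C(=C)C(=O)[C@@H]1O[Si](C)(C)C(C)(C)C | intermediate
16 | α-methylene ketone with C2 carboxylic acid | C=C(C)[C@H]1C[C@](C)([C@@H](C)CC(=O)O)C(=C)C(=O)[C@@H]1O[Si](C)(C)C(C)(C)C | intermediate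
17 | Se-phenyl selenoester (key precursor) | C=C(C)[C@H]1C[C@](C)([C@@H](C)CC(=O)[Se]c2ccccc2)C(=C)C(=O)[C@@H]1O[Si](C)(C)C(C)(C)C | intermediate
18 | cis-decalin-2,9-dione, 10β-H, 8α-OTBS (key product) | C=C(C)[C@H]1C[C@@]2(C)[C@H](CC(=O)C[C@@H]2C)C(=O)[C@@H]1O[Si](C)(C)C(C)(C)C | intermediate
19 | C2 ethylene ketal of 18 | C=C(C)[C@H]1C[C@@]2(C)[C@H](CC3(C[C@@H]2C)OCCO3)C(=O)[C@@H]1O[Si](C)(C)C(C)(C)C | intermediate
20 | 9α-alcohol | C=C(C)[C@H]1C[C@@]2(C)[C@H](CC3(C[C@@H]2C)OCCO3)[C@H](O)[C@@H]1O[Si](C)(C)C(C)(C)C | intermediate
21 | tigloyl chloride, (E)-2-methylbut-2-enoyl chloride | C/C=C(\C)C(=O)Cl | starting material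
22 | 9α-tiglate, 8α-OTBS, C2 ketal | C=C(C)[C@H]1C[C@@]2(C)[C@H](CC3(C[C@@H]2C)OCCO3)[C@H](OC(=O)/C(C)=C/C)[C@@H]1O[Si](C)(C)C(C)(C)C | intermediate
23 | 8α-hydroxy-9α-tigloyloxy 2-ketone | C=C(C)[C@H]1C[C@@]2(C)[C@H](CC(=O)C[C@@H]2C)[C@H](OC(=O)/C(C)=C/C)[C@@H]1O | intermediate
24 | (R)-2-methylbutanoic acid | CC[C@@H](C)C(=O)O | starting material
25 | CNP0312791.1 | C=C(C)[C@H]1C[C@@]2(C)[C@H](CC(=O)C[C@@H]2C)[C@H](OC(=O)/C(C)=C/C)[C@@H]1OC(=O)[C@H](C)CC | target

Total step count: 17. Longest linear sequence: 16 (steps 1–4 and 6–17; step 5 is a one-step side branch).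

**Steps most likely to fail**

**Step 6.**
- What may go wrong: the stannane may be too weak a nucleophile for the tetrasubstituted, α′-oxygenated enone, giving slow 1,4-addition, competing 1,2-attack or protodestannylation. The open transition state may also discriminate poorly between the two faces of the crotyl terminus, which would erode C4. The E-stannane is expected to lean towards the wrong C4 epimer, so loss of Z purity would add to this.
- Fallback: it sets out from 6 and changes the nucleophile class. Methyl propanoate is converted (LiN(i-Pr)2, TBSCl) into the (E)-silyl ketene acetal of methyl propanoate F1. A Mukaiyama–Michael addition of this much stronger π-nucleophile under catalytic TBSOTf, with silyl transfer to O9, should give the C3 methyl ester F2. In F2, C4 lies α to a carbonyl group, so an unwanted epimer can be separated and re-equilibrated with NaOMe. Reduction with i-Bu2AlH at −78 °C gives the C3 aldehyde F3, and Wittig methylenation with Ph3P=CH2 comes back to the route at 10.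

**Step 12.**
- What may go wrong: hydrogen transfer to the acyl radical before ring closure, decarbonylation, or stannyl radical addition to C1 (hydrostannation of the enone) may outrun the cyclisation.
- Fallback: it sets out from 15 and makes the same C1–C2 bond by polar umpolung. Dess–Martin oxidation gives the C2 aldehyde F4. An intramolecular Stetter reaction (thiazolium-derived carbene, Et3N, dioxane, heat) then adds the acyl anion equivalent to C1 of the α-methylene ketone. The basic medium equilibrates C10 to the cis fusion, and the sequence comes back at 18.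

**Step 15.**
- What may go wrong: acylation of the axial 9α-hydroxyl group, which sits on the concave face next to the bulky C8 silyl ether, may be very slow. Forcing conditions may then bring silyl migration or deconjugation of the acyl donor.
- Fallback: it sets out from 20 and reverses the order of the two acylations.
  - Bu4NF in THF gives the 8α,9α-diol ketal F5.
  - The unhindered equatorial 8α-hydroxyl group is esterified selectively with 24 (DCC, DMAP, 0 °C) to the 8-mono(2-methylbutanoate) F6.
  - The 9α-hydroxyl group, now free of the silyl neighbour, is tigloylated with 21 (DMAP, pyridine, heat) to the diester ketal F7.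
  - Dilute aqueous HCl in THF removes the ketal and comes back at 25.

**Further compounds**
F1 | step 6 | (E)-1-methoxy-1-(tert-butyldimethylsilyloxy)prop-1-ene | C/C=C(/O[Si](C)(C)C(C)(C)C)OC
F2 | step 6 | C3 methyl ester, C9=C10 TBS enol ether | C=C(C)[C@H]1C[C@](C)([C@@H](C)C(=O)OC)C(C)=C(O[Si](C)(C)C(C)(C)C)[C@@H]1O[Si](C)(C)C(C)(C)C
F3 | step 6 | C3 aldehyde, C9=C10 TBS enol ether | C=C(C)[C@H]1C[C@](C)([C@@H](C)C=O)C(C)=C(O[Si](C)(C)C(C)(C)C)[C@@H]1O[Si](C)(C)C(C)(C)C
F4 | step 12 | C2 aldehyde of the α-methylene ketone | C=C(C)[C@H]1C[C@](C)([C@@H](C)CC=O)C(=C)C(=O)[C@@H]1O[Si](C)(C)C(C)(C)C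
F5 | step 15 | 8α,9α-diol C2 ketal | C=C(C)[C@H]1C[C@@]2(C)[C@H](CC3(C[C@@H]2C)OCCO3)[C@H](O)[C@@H]1O
F6 | step 15 | 8α-[(R)-2-methylbutanoyloxy]-9α-ol C2 ketal | C=C(C)[C@H]1C[C@@]2(C)[C@H](CC3(C[C@@H]2C)OCCO3)[C@H](O)[C@@H]1OC(=O)[C@H](C)CC
F7 | step 15 | diester C2 ketal | C=C(C)[C@H]1C[C@@]2(C)[C@H](CC3(C[C@@H]2C)OCCO3)[C@H](OC(=O)/C(C)=C/C)[C@@H]1OC(=O)[C@H](C)CC
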